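The heterocyclic ring C is made of O1 and C4a, both part of ring A, tied through the chain C4–C3–C2 to C1' of ring B, and C4 is a carbonyl carbon that carbon monoxide can deliver. The route therefore disconnects C4a–C4, C4–C3 and O1–C2 at the flavone oxidation level: one palladium-catalysed carbonylative annulation unites an ortho-iodophenol, CO and a terminal aryl alkyne and closes ring C in the same flask. Its precursors are 6-iodo-2-prenyl-3-(triisopropylsilyloxy)phenol (ring A) and 6-ethynyl-2,2-dimethyl-7-(triisopropylsilyloxy)chromene (ring B). Asymmetric copper hydride conjugate reduction then sets C2 as S, and buffered fluoride frees both phenols.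

Key step: step 11

Assumption: the sense of induction of the copper hydride reduction is assigned on a model flavone; (S)-DTBM-SEGPHOS is written in step 12, and its mirror image is used instead if the model shows that it gives the 2R ketone.

Step 1
Reactants: 1 resorcinol (benzene-1,3-diol)
Product: 2 1,3-bis(methoxymethoxy)benzene
Conditions: MOMCl, i-Pr2NEt, CH2Cl2, 0 °C → rt
Reagents that add atoms: chloromethyl methyl ether, COCCl
Why: Both phenols are alkylated by the chloromethyl ether (Williamson-type O-alkylation), which gives two MOM acetals that will direct the two lithiations that follow.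

Step 2
Reactants: 2 1,3-bis(methoxymethoxy)benzene; 3 prenyl bromide (1-bromo-3-methylbut-2-ene)
Product: 5 1,3-bis(methoxymethoxy)-2-(3-methylbut-2-enyl)benzene, via C2 aryllithium 4 (not isolated)
Conditions: n-BuLi, THF, 0 °C → rt; then CuBr·SMe2 (10 mol %), 3, −78 °C → rt
Reagents that add atoms: none
Why: Directed ortho-metalation puts lithium at C2 between the two coordinating OMOM groups, and the aryl nucleophile, passed through copper, couples with the primary carbon of prenyl bromide in an SN2 allylation.

Step 3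
Reactants: 5 1,3-bis(methoxymethoxy)-2-(3-methylbut-2-enyl)benzene
Product: 7 1-iodo-2,4-bis(methoxymethoxy)-3-(3-methylbut-2-enyl)benzene, via C4 aryllithium 6 (not isolated)
Conditions: n-BuLi, TMEDA, THF, −20 → 0 °C; then I2, THF, −78 °C; aq. Na2S2O3
Reagents that add atoms: iodine, [I][I]
Why: A second directed ortho-metalation takes the ring proton next to an OMOM group (C4 and C6 are equivalent), and the aryllithium is iodinated at −78 °C, so the iodine enters at a defined carbon without an electrophilic iodinating agent that could attack the prenyl alkene.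

Step 4
Reactants: 7 1-iodo-2,4-bis(methoxymethoxy)-3-(3-methylbut-2-enyl)benzene
Product: 8 4-iodo-2-(3-methylbut-2-enyl)benzene-1,3-diol
Conditions: HCl (2 M in MeOH), 0 °C → rt
Reagents that add atoms: none
Why: Acid-catalysed acetal exchange with methanol removes both MOM groups as dimethoxymethane, and dilute acid at or below room temperature should be too mild to protonate the trisubstituted alkene, which would otherwise cyclise onto the neighbouring phenol.

Step 5
Reactants: 8 4-iodo-2-(3-methylbut-2-enyl)benzene-1,3-diol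
Product: 9 6-iodo-2-(3-methylbut-2-enyl)-3-(triisopropylsilyloxy)phenol
Conditions: TIPSCl (1.05 equiv), imidazole, DMF, 0 °C
Reagents that add atoms: chlorotriisopropylsilane, CC(C)[Si](Cl)(C(C)C)C(C)C
Why: Imidazole-mediated silyl ether formation with a bulky silyl chloride should occur at the hydroxyl that has only one ortho substituent, because the other hydroxyl sits between the prenyl CH2 and the iodine and is shielded, which leaves exactly the ortho-iodophenol needed for the annulation.

Step 6
Reactants: 10 4-bromoresorcinol (4-bromobenzene-1,3-diol); 11 3-methylbut-2-enoic acid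
Product: 13 6-bromo-7-hydroxy-2,2-dimethylchroman-4-one, via aryl enone 12 (not isolated)
Conditions: P2O5, MeSO3H, 70 °C
Reagents that add atoms: none
Why: Friedel–Crafts acylation takes place at the only unhindered ring carbon that is ortho to one hydroxyl and para to the other (C6 of the resorcinol), and the ortho-hydroxyl then adds to the enone in an intramolecular oxa-Michael reaction that closes the chromanone.

Step 7
Reactants: 13 6-bromo-7-hydroxy-2,2-dimethylchroman-4-one
Product: 14 6-bromo-2,2-dimethyl-7-(triisopropylsilyloxy)chroman-4-one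
Conditions: TIPSCl, imidazole, DMF, rt
Reagents that add atoms: chlorotriisopropylsilane, CC(C)[Si](Cl)(C(C)C)C(C)C
Why: Imidazole-mediated silylation of the acidic phenol gives a TIPS ether that is bulky enough to survive the hydride reduction, the later carbonate methanolysis and the hot amine of the annulation.

Step 8
Reactants: 14 6-bromo-2,2-dimethyl-7-(triisopropylsilyloxy)chroman-4-one
Product: 16 6-bromo-2,2-dimethyl-7-(triisopropylsilyloxy)-2H-chromene, via chromanol 15 (not isolated)
Conditions: NaBH4, EtOH/THF, 0 °C; then p-TsOH·H2O (cat.), toluene, 60 °C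
Reagents that add atoms: none
Why: Borohydride reduction gives the benzylic alcohol, which loses water under acid catalysis by an E1 dehydration through a cation stabilised by the ring oxygen and the para silyloxy group, forming the 3,4-double bond of the chromene.

Step 9
Reactants: 16 6-bromo-2,2-dimethyl-7-(triisopropylsilyloxy)-2H-chromene; 17 ethynyltrimethylsilane
Product: 18 2,2-dimethyl-7-(triisopropylsilyloxy)-6-[(trimethylsilyl)ethynyl]-2H-chromene
Conditions: PdCl2(PhCN)2 (3 mol %), P(t-Bu)3·HBF4 (6 mol %), CuI (2 mol %), i-Pr2NH, dioxane, rt → 45 °C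
Reagents that add atoms: none
Why: Sonogashira coupling, in which the bulky electron-rich P(t-Bu)3 ligand allows oxidative addition of zerovalent palladium into the electron-rich, ortho-substituted aryl bromide near room temperature, and which avoids an ortho-silyloxy aryllithium that would suffer silyl migration from oxygen to carbon.

Step 10
Reactants: 18 2,2-dimethyl-7-(triisopropylsilyloxy)-6-[(trimethylsilyl)ethynyl]-2H-chromene
Product: 19 6-ethynyl-2,2-dimethyl-7-(triisopropylsilyloxy)-2H-chromene
Conditions: K2CO3 (0.2 equiv), MeOH/THF, 0 °C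
Reagents that add atoms: none
Why: Catalytic methoxide cleaves the C(sp)–Si bond (protodesilylation) quickly at 0 °C, conditions under which the hindered aryl TIPS ether should stay intact.

Step 11
Reactants: 9 6-iodo-2-(3-methylbut-2-enyl)-3-(triisopropylsilyloxy)phenol; 19 6-ethynyl-2,2-dimethyl-7-(triisopropylsilyloxy)-2H-chromene; 20 carbon monoxide
Product: 23 2-[2,2-dimethyl-7-(triisopropylsilyloxy)-2H-chromen-6-yl]-8-(3-methylbut-2-enyl)-7-(triisopropylsilyloxy)-4H-chromen-4-one, via ynone 21 (not isolated), via enaminone 22 (not isolated)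
Conditions: PdCl2(PPh3)2 (5 mol %), CO (20 bar), Et2NH, 100 °C, no copper salt
Reagents that add atoms: none
Why: Zerovalent palladium, formed in the flask from the divalent precatalyst, inserts into the C–I bond of 9 (the future C4a), CO inserts to give an acylpalladium species, and amine-assisted transfer of the acetylide of 19 followed by reductive elimination forms ynone 21 (bonds C4a–C4 and C4–C3). Et2NH adds to C2 of 21 to give enaminone 22, and the ring A hydroxyl then attacks C2 and expels the amine, so ring C closes by a 6-endo addition–elimination (bond O1–C2) and the 5-exo path to an aurone is bypassed. The closest known reaction type is the palladium-catalysed carbonylative annulation of ortho-iodophenols with terminal alkynes in a secondary amine, which gives flavones. No stereocentre is formed. The step needs carbonylation to outrun direct alkynylation, which the CO pressure and the absence of copper should secure, and it needs only the ring A hydroxyl to cyclise, which the TIPS ether at O2' guarantees by blocking benzofuran formation on ring B. The prenyl and chromene alkenes are not positioned to reach the arylpalladium centre and should pass through unchanged.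

Step 12
Reactants: 23 2-[2,2-dimethyl-7-(triisopropylsilyloxy)-2H-chromen-6-yl]-8-(3-methylbut-2-enyl)-7-(triisopropylsilyloxy)-4H-chromen-4-one
Product: 24 (2S)-2-[2,2-dimethyl-7-(triisopropylsilyloxy)-2H-chromen-6-yl]-8-(3-methylbut-2-enyl)-7-(triisopropylsilyloxy)-2,3-dihydro-4H-chromen-4-one
Conditions: Cu(OAc)2·H2O (5 mol %), (S)-DTBM-SEGPHOS (5.5 mol %), (EtO)2MeSiH, t-BuOH, toluene, 0 °C → rt
Reagents that add atoms: none
Why: A bisphosphine-ligated copper hydride (monovalent copper, formed from Cu(OAc)2 and the silane) delivers hydride to C2 of the chromone enone in an asymmetric conjugate reduction, the chiral ligand choosing the face so that C2 becomes S, and t-BuOH protonates the copper enolate to release the ketone and turn the catalyst over, while the isolated and styrenic alkenes are not activated enough to react.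

Step 13
Reactants: 24 (2S)-2-[2,2-dimethyl-7-(triisopropylsilyloxy)-2H-chromen-6-yl]-8-(3-methylbut-2-enyl)-7-(triisopropylsilyloxy)-2,3-dihydro-4H-chromen-4-one
Product: 25 (2S)-7-hydroxy-2-(7-hydroxy-2,2-dimethyl-2H-chromen-6-yl)-8-(3-methylbut-2-enyl)-2,3-dihydro-4H-chromen-4-one
Conditions: Bu4NF, AcOH (1:1), THF, 0 °C
Reagents that add atoms: none
Why: Fluoride cleaves both aryl O–Si bonds (desilylation), and the acetic acid buffer keeps the medium near neutral so that the flavanone should not open by a retro-oxa-Michael reaction and C2 should keep its S configuration, while the ortho-prenyl phenol is never exposed to strong acid.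

Compound list
1 | resorcinol (benzene-1,3-diol) | Oc1cccc(O)c1 | starting material
2 | 1,3-bis(methoxymethoxy)benzene | COCOc1cccc(OCOC)c1 | intermediate
3 | prenyl bromide (1-bromo-3-methylbut-2-ene) | CC(C)=CCBr | starting material
4 | [2,6-bis(methoxymethoxy)phenyl]lithium | [Li]c1c(OCOC)cccc1OCOC | intermediate
5 | 1,3-bis(methoxymethoxy)-2-(3-methylbut-2-enyl)benzene | COCOc1cccc(OCOC)c1CC=C(C)C | intermediate
6 | [2,4-bis(methoxymethoxy)-3-(3-methylbut-2-enyl)phenyl]lithium | [Li]c1ccc(OCOC)c(CC=C(C)C)c1OCOC | intermediate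
7 | 1-iodo-2,4-bis(methoxymethoxy)-3-(3-methylbut-2-enyl)benzene | Ic1ccc(OCOC)c(CC=C(C)C)c1OCOC | intermediate
8 | 4-iodo-2-(3-methylbut-2-enyl)benzene-1,3-diol | Ic1ccc(O)c(CC=C(C)C)c1O | intermediate
9 | 6-iodo-2-(3-methylbut-2-enyl)-3-(triisopropylsilyloxy)phenol | Ic1ccc(O[Si](C(C)C)(C(C)C)C(C)C)c(CC=C(C)C)c1O | intermediate
10 | 4-bromoresorcinol (4-bromobenzene-1,3-diol) | Oc1ccc(Br)c(O)c1 | starting material
11 | 3-methylbut-2-enoic acid | CC(C)=CC(=O)O | starting material
12 | 1-(5-bromo-2,4-dihydroxyphenyl)-3-methylbut-2-en-1-one | CC(C)=CC(=O)c1cc(Br)c(O)cc1O | intermediate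
13 | 6-bromo-7-hydroxy-2,2-dimethylchroman-4-one | CC1(C)CC(=O)c2cc(Br)c(O)cc2O1 | intermediate
14 | 6-bromo-2,2-dimethyl-7-(triisopropylsilyloxy)chroman-4-one | CC1(C)CC(=O)c2cc(Br)c(O[Si](C(C)C)(C(C)C)C(C)C)cc2O1 | intermediate
15 | 6-bromo-2,2-dimethyl-7-(triisopropylsilyloxy)chroman-4-ol (racemic) | CC1(C)CC(O)c2cc(Br)c(O[Si](C(C)C)(C(C)C)C(C)C)cc2O1 | intermediate
16 | 6-bromo-2,2-dimethyl-7-(triisopropylsilyloxy)-2H-chromene | CC1(C)C=Cc2cc(Br)c(O[Si](C(C)C)(C(C)C)C(C)C)cc2O1 | intermediate
17 | ethynyltrimethylsilane | C#C[Si](C)(C)C | starting material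
18 | 2,2-dimethyl-7-(triisopropylsilyloxy)-6-[(trimethylsilyl)ethynyl]-2H-chromene | CC1(C)C=Cc2cc(C#C[Si](C)(C)C)c(O[Si](C(C)C)(C(C)C)C(C)C)cc2O1 | intermediate
19 | 6-ethynyl-2,2-dimethyl-7-(triisopropylsilyloxy)-2H-chromene | C#Cc1cc2c(cc1O[Si](C(C)C)(C(C)C)C(C)C)OC(C)(C)C=C2 | intermediate
20 | carbon monoxide | [C-]#[O+] | starting material
21 | 3-[2,2-dimethyl-7-(triisopropylsilyloxy)-2H-chromen-6-yl]-1-[2-hydroxy-3-(3-methylbut-2-enyl)-4-(triisopropylsilyloxy)phenyl]prop-2-yn-1-one | CC(C)=CCc1c(O[Si](C(C)C)(C(C)C)C(C)C)ccc(C(=O)C#Cc2cc3c(cc2O[Si](C(C)C)(C(C)C)C(C)C)OC(C)(C)C=C3)c1O | intermediate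
22 | 3-(diethylamino)-3-[2,2-dimethyl-7-(triisopropylsilyloxy)-2H-chromen-6-yl]-1-[2-hydroxy-3-(3-methylbut-2-enyl)-4-(triisopropylsilyloxy)phenyl]prop-2-en-1-one (alkene geometry not defined) | CC(C)=CCc1c(O[Si](C(C)C)(C(C)C)C(C)C)ccc(C(=O)C=C(N(CC)CC)c2cc3c(cc2O[Si](C(C)C)(C(C)C)C(C)C)OC(C)(C)C=C3)c1O | intermediate
23 | 2-[2,2-dimethyl-7-(triisopropylsilyloxy)-2H-chromen-6-yl]-8-(3-methylbut-2-enyl)-7-(triisopropylsilyloxy)-4H-chromen-4-one | CC(C)=CCc1c(O[Si](C(C)C)(C(C)C)C(C)C)ccc2c1OC(c1cc3c(cc1O[Si](C(C)C)(C(C)C)C(C)C)OC(C)(C)C=C3)=CC2=O | intermediate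
24 | (2S)-2-[2,2-dimethyl-7-(triisopropylsilyloxy)-2H-chromen-6-yl]-8-(3-methylbut-2-enyl)-7-(triisopropylsilyloxy)-2,3-dihydro-4H-chromen-4-one | CC(C)=CCc1c(O[Si](C(C)C)(C(C)C)C(C)C)ccc2c1O[C@H](c1cc3c(cc1O[Si](C(C)C)(C(C)C)C(C)C)OC(C)(C)C=C3)CC2=O | intermediate
25 | (2S)-7-hydroxy-2-(7-hydroxy-2,2-dimethyl-2H-chromen-6-yl)-8-(3-methylbut-2-enyl)-2,3-dihydro-4H-chromen-4-one | CC(C)=CCc1c(O)ccc2c1O[C@H](c1cc3c(cc1O)OC(C)(C)C=C3)CC2=O | target

Total step count: 13.
Longest linear sequence: 8 steps (steps 1–5, then 11–13; the branch of steps 6–10 followed by 11–13 is equally long).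

Steps most likely to fail

Step 11. The arylpalladium species may couple with the alkyne before CO has inserted, or oxidative addition into the electron-rich aryl iodide may be so slow that the alkyne is consumed by oligomerisation. The fallback brings C4 in as a formyl carbon instead of CO. It sets out from 9 and 19. Treating 9 with n-BuLi (2.2 equiv, THF, −78 °C) removes the hydroxyl proton and exchanges the iodine to give the lithium 2-lithiophenoxide F1, and DMF converts this into 2-hydroxy-3-(3-methylbut-2-enyl)-4-(triisopropylsilyloxy)benzaldehyde F2. Alkyne 19 is deprotonated with n-BuLi to the lithium acetylide F3, which adds to the lithium phenoxide of F2 (preformed with LiN(SiMe3)2) to give the racemic propargylic alcohol F4. MnO2 in CH2Cl2 oxidises F4 to ynone 21, where the route is rejoined: warming 21 in Et2NH alone closes ring C through 22 to 23.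

Step 12. Hydride transfer to C2 may be slow because the ortho-silyloxy aryl group crowds that carbon, and the facial selectivity may be poor. The fallback sets stereochemistry by resolution of the ketone. It sets out from 23. An achiral copper hydride (Cu(OAc)2·H2O, 1,2-bis(diphenylphosphino)benzene, polymethylhydrosiloxane, t-BuOH, toluene) should give the racemic flavanone bis-TIPS ether F5. Kinetic resolution by Noyori-type asymmetric transfer hydrogenation (Cp*RhCl(TsDPEN), HCO2H/Et3N, with the catalyst antipode that reduces the 2R ketone) converts the unwanted enantiomer into the cis-(2R,4R)-flavan-4-ol F6 and leaves 24, which is separated by chromatography and taken into step 13.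

Step 3. The base may remove a proton from the benzylic and allylic CH2 of the prenyl group instead of from the ring, and some iodine may add to the alkene during the quench. The fallback fixes the site of lithium by halogen–lithium exchange. It sets out from 10. MOMCl and i-Pr2NEt give 1-bromo-2,4-bis(methoxymethoxy)benzene F7. LiN(i-Pr)2 (THF, −78 °C) removes the proton between the two OMOM groups to give the aryllithium F8, and prenyl bromide 3 with CuBr·SMe2 (10 mol %) gives 1-bromo-2,4-bis(methoxymethoxy)-3-(3-methylbut-2-enyl)benzene F9. t-BuLi (2 equiv, −78 °C) then exchanges the bromine and delivers aryllithium 6, where the route is rejoined before the iodine quench of step 3.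

Further compounds
F1 | step 11 | lithium 2-lithio-6-(3-methylbut-2-enyl)-5-(triisopropylsilyloxy)phenoxide | [Li]Oc1c([Li])ccc(O[Si](C(C)C)(C(C)C)C(C)C)c1CC=C(C)C
F2 | step 11 | 2-hydroxy-3-(3-methylbut-2-enyl)-4-(triisopropylsilyloxy)benzaldehyde | O=Cc1ccc(O[Si](C(C)C)(C(C)C)C(C)C)c(CC=C(C)C)c1O
F3 | step 11 | {[2,2-dimethyl-7-(triisopropylsilyloxy)-2H-chromen-6-yl]ethynyl}lithium | [Li]C#Cc1cc2c(cc1O[Si](C(C)C)(C(C)C)C(C)C)OC(C)(C)C=C2
F4 | step 11 | 3-[2,2-dimethyl-7-(triisopropylsilyloxy)-2H-chromen-6-yl]-1-[2-hydroxy-3-(3-methylbut-2-enyl)-4-(triisopropylsilyloxy)phenyl]prop-2-yn-1-ol (racemic) | CC(C)=CCc1c(O[Si](C(C)C)(C(C)C)C(C)C)ccc(C(O)C#Cc2cc3c(cc2O[Si](C(C)C)(C(C)C)C(C)C)OC(C)(C)C=C3)c1O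
F5 | step 12 | 2-[2,2-dimethyl-7-(triisopropylsilyloxy)-2H-chromen-6-yl]-8-(3-methylbut-2-enyl)-7-(triisopropylsilyloxy)-2,3-dihydro-4H-chromen-4-one (racemic) | CC(C)=CCc1c(O[Si](C(C)C)(C(C)C)C(C)C)ccc2c1OC(c1cc3c(cc1O[Si](C(C)C)(C(C)C)C(C)C)OC(C)(C)C=C3)CC2=O
F6 | step 12 | (2R,4R)-2-[2,2-dimethyl-7-(triisopropylsilyloxy)-2H-chromen-6-yl]-8-(3-methylbut-2-enyl)-7-(triisopropylsilyloxy)chroman-4-ol | CC(C)=CCc1c(O[Si](C(C)C)(C(C)C)C(C)C)ccc2c1O[C@@H](c1cc3c(cc1O[Si](C(C)C)(C(C)C)C(C)C)OC(C)(C)C=C3)C[C@H]2O
F7 | step 3 | 1-bromo-2,4-bis(methoxymethoxy)benzene | COCOc1ccc(Br)c(OCOC)c1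
F8 | step 3 | [3-bromo-2,6-bis(methoxymethoxy)phenyl]lithium | [Li]c1c(OCOC)ccc(Br)c1OCOC
F9 | step 3 | 1-bromo-2,4-bis(methoxymethoxy)-3-(3-methylbut-2-enyl)benzene | COCOc1ccc(Br)c(OCOC)c1CC=C(C)C
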